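**Retrosynthetic overview**
- Target ⇐ catalyst-controlled reduction of a 2-methylenecycloheptanone, itself made by an oxidative semipinacol ring expansion (1,2-shift of C8) of a 1-vinylcyclohexanol: the seven-membered ring is formed last, six → seven.
- Side chain: acetate on C12 after α-selective prenylbarium addition to a C12 aldehyde, unmasked from a cis-fused C3–O/C12 γ-lactone via its Weinreb amide.
- Five-membered ring (C1–C10 bond, exocyclic CH2, C10–OH): samarium ketyl–alkyne closure between trans C2-ethynyl and C8-CH2CHO arms.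
- Lactone (C4–C11 bond, C4 and C11): intramolecular Reformatsky-type Michael addition of a C3 O-(2-bromopropanoate) onto the C4=C5 enone.
- trans C2/C8 arms: alkynylalane conjugate addition and enolate allylation on (R)-4-silyloxycyclohexenone. Ring order: six-membered ring (bought), lactone, five-membered ring, ring expansion to seven.

Assumption: enone 1 is bought as its TBS ether (eight non-hydrogen atoms without the protecting group).

Locants for bi- and tricyclic compounds are those of the target: five-membered ring C1–C2–C8–C9–C10 (C1 carries the exocyclic CH2), seven-membered ring C2–C3–C4–C5–C6–C7–C8, side chain C11 (CHMe), C12 (C–O), C13–C15. In the hydrindane intermediates C6 is bonded directly to C8.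

**Step 1**
Reactants: 1 (R)-4-[(tert-butyldimethylsilyl)oxy]cyclohex-2-en-1-one; 2 lithium (trimethylsilyl)acetylide; 3 allyl iodide
Product: 6 (2R,3S,4R)-2-allyl-4-[(tert-butyldimethylsilyl)oxy]-3-[(trimethylsilyl)ethynyl]cyclohexan-1-one, via alkynylalane 4 (not isolated), via aluminium enolate 5 (not isolated)
Conditions: 2, Et2AlCl, Et2O, 0 °C; 1, Ni(acac)2 (5 mol %), i-Bu2AlH (5 mol %), −5 °C; then MeLi, DMPU, 3, THF, −78 → −20 °C
Reagents that add atoms: none
Why: Nickel-catalysed conjugate addition of the alkynylalane to the cyclic enone occurs anti to the adjacent silyloxy group (sets C2), and the aluminium enolate, activated as its methyl ate complex, is allylated trans to the new alkynyl group (sets C8), a three-component conjugate addition–enolate alkylation.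

**Step 2**
Reactants: 6
Product: 8 (4R,5S,6R)-6-allyl-4-[(tert-butyldimethylsilyl)oxy]-5-[(trimethylsilyl)ethynyl]cyclohex-2-en-1-one, via α-phenylselanyl ketone 7 (not isolated)
Conditions: LiN(i-Pr)2, THF, −78 °C; PhSeBr; then H2O2, pyridine, CH2Cl2, 0 → 23 °C
Reagents that add atoms: none
Why: The kinetic enolate forms at the unsubstituted α-methylene rather than the allyl-bearing α-carbon, and α-selenenylation followed by selenoxide syn-elimination (Reich–Sharpless) gives the enone without touching the stereocentres and without the palladium-mediated cycloalkenylation the allyl group would risk under Saegusa conditions.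

**Step 3**
Reactants: 8; 9 2-bromopropanoyl bromide
Product: 10 (1R,5R,6S)-5-allyl-4-oxo-6-[(trimethylsilyl)ethynyl]cyclohex-2-en-1-yl 2-bromopropanoate (both epimers at CHBr)
Conditions: 9 (1.5 equiv), SnBr2 (10 mol %), CH2Cl2, 23 °C
Reagents that add atoms: none
Why: Lewis-acid-catalysed acylative cleavage of a silyl ether by an acid bromide (Oriyama-type) exchanges the silyl group for the α-bromo ester in one operation, with retention at the carbinol carbon because only the O–Si bond breaks.

**Step 4**
Reactants: 10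
Product: 12 (3S,3aS,6R,7S,7aR)-6-allyl-7-ethynyl-3-methyloctahydro-1-benzofuran-2,5-dione, via silylalkyne lactone 11 (not isolated)
Conditions: SmI2 (2.2 equiv), THF, −78 °C; then K2CO3, MeOH, 23 °C; 1 M HCl
Reagents that add atoms: none
Why: Two-electron reduction of the α-bromo ester gives a samarium ester enolate (Reformatsky-type) that adds 5-exo-trig to the tethered enone from the face of the ester oxygen, so the γ-lactone is cis-fused (sets C4), and the K2CO3/MeOH stage removes the alkynyl silane and equilibrates the lactone α-carbon to the convex-face methyl epimer (sets C11).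

**Step 5**
Reactants: 12
Product: 13 2-[(3S,3aS,6R,7S,7aR)-7-ethynyl-3-methyl-2,5-dioxooctahydro-1-benzofuran-6-yl]acetaldehyde
Conditions: O3 (1 equiv), CH2Cl2/MeOH, −78 °C; Me2S
Reagents that add atoms: ozone (O=[O+][O-])
Why: Ozonolysis with reductive work-up; the terminal alkene reacts far faster than the terminal alkyne, so one equivalent of ozone cleaves only the allyl group.

**Step 6**
Reactants: 13
Product: 14 (2S,3R,4S,8R,10S,11S)-10-hydroxy-1-methylidene-6-oxo-trans-hydrindane 3,12-lactone
Conditions: SmI2 (2.2 equiv), HMPA, t-BuOH, THF, −78 °C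
Reagents that add atoms: none
Why: Samarium ketyl–alkyne cyclisation (Molander type): the aldehyde is reduced faster than the ketone, the ketyl closes 5-exo-dig between the two equatorial arms (trans ring fusion untouched), the vinyl radical is reduced and protonated to the exocyclic methylene, and C10 is set because the O–Sm bond avoids the alkyne π-system and takes the pseudo-axial α position allowed by the twist of the trans-fused ring.

**Step 7**
Reactants: 14; 15 vinylmagnesium bromide
Product: 16 (2S,3R,4S,6R,8R,10S,11S)-6-ethenyl-6,10-dihydroxy-1-methylidene-trans-hydrindane 3,12-lactone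
Conditions: 15 (2.5 equiv), LaCl3·2LiCl (30 mol %), THF, −78 °C
Reagents that add atoms: none
Why: Lanthanum-assisted Grignard 1,2-addition to the ketone, which is far more electrophilic than the γ-lactone at −78 °C; the vinyl group enters from the β face anti to the axial C4–C11 bond, and this carbinol centre is erased in step 13.

**Step 8**
Reactants: 16
Product: 17 (2S)-2-[(2S,3R,4S,6R,8R,10S)-6-ethenyl-3,6,10-trihydroxy-1-methylidene-trans-hydrindan-4-yl]-N-methoxy-N-methylpropanamide
Conditions: AlMe3, MeNH(OMe), CH2Cl2, 0 → 23 °C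
Reagents that add atoms: N,O-dimethylhydroxylamine (CNOC)
Why: Weinreb aminolysis of the lactone with the aluminium amide opens the ring to the N-methoxy-N-methylamide and frees the C3 hydroxyl without touching any stereocentre.

**Step 9**
Reactants: 17
Product: 18 the 3,10-bis(triethylsilyl) ether of 17
Conditions: Et3SiCl (2.5 equiv), imidazole, DMF, 23 °C
Reagents that add atoms: chlorotriethylsilane (CC[Si](Cl)(CC)CC)
Why: Silyl chloride/imidazole silylation caps the two secondary alcohols (C3, C10) while the tertiary allylic C6 hydroxyl is too hindered to react, and capping C3 prevents relactonisation.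

**Step 10**
Reactants: 18
Product: 19 (2S)-2-[(2S,3R,4S,6R,8R,10S)-6-ethenyl-6-hydroxy-1-methylidene-3,10-bis(triethylsilyloxy)-trans-hydrindan-4-yl]propanal
Conditions: i-Bu2AlH, THF, −78 °C; aq. potassium sodium tartrate
Reagents that add atoms: none
Why: i-Bu2AlH reduction of a Weinreb amide stops at the aldehyde because the chelated tetrahedral intermediate survives until work-up.

**Step 11**
Reactants: 19; 20 1-chloro-3-methylbut-2-ene (prenyl chloride)
Product: 22 (2S,3S)-2-[(2S,3R,4S,6R,8R,10S)-6-ethenyl-6-hydroxy-1-methylidene-3,10-bis(triethylsilyloxy)-trans-hydrindan-4-yl]-6-methylhept-5-en-3-ol, via prenylbarium chloride 21 (not isolated)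
Conditions: BaI2, lithium biphenylide, THF, 23 °C; 20, −78 °C; then 19, −78 °C
Reagents that add atoms: none
Why: Allylic barium reagents add to aldehydes through their α-carbon (Yamamoto allylbarium addition), giving the linear prenyl carbinol, and Felkin–Anh attack anti to the ring substituent on C11 gives the 11,12-syn (12S) alcohol.

**Step 12**
Reactants: 22
Product: 23 the 12-acetate of 22
Conditions: Ac2O, pyridine, DMAP (5 mol %), CH2Cl2, 0 °C
Reagents that add atoms: acetic anhydride (CC(=O)OC(C)=O)
Why: DMAP-catalysed acetylation of the only secondary alcohol; the tertiary allylic alcohol does not acylate at 0 °C.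

**Step 13**
Reactants: 23
Product: 24 (2S,3R,4S,8R,10S)-4-[(2S,3S)-3-acetoxy-6-methylhept-5-en-2-yl]-1,7-dimethylidene-3,10-bis(triethylsilyloxy)-trans-bicyclo[5.3.0]decan-6-one
Conditions: Pd(MeCN)4(BF4)2 (10 mol %), 1,4-benzoquinone (1.5 equiv), 2,6-di-tert-butylpyridine (20 mol %), 4 Å MS, CH2Cl2, 0 → 23 °C
Reagents that add atoms: none
Why: Proposed new method: cationic divalent palladium binds the vinyl group of the tertiary allylic alcohol, the better-migrating secondary ring carbon C8 shifts from C6 to the internal alkene carbon anti to palladium while the hydroxyl collapses to the C6 ketone (semipinacol 1,2-shift, six- to seven-membered ring, C8 migrating with retention), the primary alkylpalladium then loses the C7 hydrogen by β-hydride elimination to give the exocyclic enone, and benzoquinone reoxidises the zerovalent palladium; the closest known reaction is the palladium-catalysed oxidative ring expansion of 1-vinylcyclobutanols to 2-methylenecyclopentanones, not shown for an unstrained cyclohexanol, where carbonyl formation and enone conjugation rather than strain release must drive the shift.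

**Step 14**
Reactants: 24
Product: 26 (2S,3R,4S,6R,8R,10S)-4-[(2S,3S)-3-acetoxy-6-methylhept-5-en-2-yl]-1,7-dimethylidene-trans-bicyclo[5.3.0]decane-3,6,10-triol (CNP0210891.3), via silyl-protected allylic alcohol 25 (not isolated)
Conditions: (S)-2-methyl-CBS-oxazaborolidine (20 mol %), catecholborane, toluene, −78 °C; then HF·pyridine, THF, 0 °C
Reagents that add atoms: none
Why: Corey–Bakshi–Shibata reduction of the α-methylene ketone (alkenyl carbon as the large group) gives the 6R allylic alcohol under catalyst control, and HF·pyridine then removes both triethylsilyl ethers without touching the acetate.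

**Compound list**
1 | (R)-4-[(tert-butyldimethylsilyl)oxy]cyclohex-2-en-1-one | O=C1C=C[C@H](O[Si](C)(C)C(C)(C)C)CC1 | starting material
2 | lithium (trimethylsilyl)acetylide | [Li]C#C[Si](C)(C)C | starting material
3 | allyl iodide | C=CCI | starting material
4 | diethyl[(trimethylsilyl)ethynyl]alane | CC[Al](CC)C#C[Si](C)(C)C | intermediate
5 | diethylaluminium enolate of (3S,4R)-4-(tert-butyldimethylsilyloxy)-3-[(trimethylsilyl)ethynyl]cyclohexanone | CC[Al](CC)OC1=C[C@@H](C#C[Si](C)(C)C)[C@H](O[Si](C)(C)C(C)(C)C)CC1 | intermediate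
6 | (2R,3S,4R)-2-allyl-4-[(tert-butyldimethylsilyl)oxy]-3-[(trimethylsilyl)ethynyl]cyclohexan-1-one | O=C1[C@H](CC=C)[C@@H](C#C[Si](C)(C)C)[C@H](O[Si](C)(C)C(C)(C)C)CC1 | intermediate
7 | 6-(phenylselanyl) derivative of 6 (both C6 epimers) | O=C1[C@H](CC=C)[C@@H](C#C[Si](C)(C)C)[C@H](O[Si](C)(C)C(C)(C)C)CC1[Se]c2ccccc2 | intermediate
8 | (4R,5S,6R)-6-allyl-4-[(tert-butyldimethylsilyl)oxy]-5-[(trimethylsilyl)ethynyl]cyclohex-2-en-1-one | O=C1C=C[C@@H](O[Si](C)(C)C(C)(C)C)[C@H](C#C[Si](C)(C)C)[C@H]1CC=C | intermediate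
9 | 2-bromopropanoyl bromide (racemic) | CC(Br)C(=O)Br | starting material
10 | (1R,5R,6S)-5-allyl-4-oxo-6-[(trimethylsilyl)ethynyl]cyclohex-2-en-1-yl 2-bromopropanoate (both CHBr epimers) | O=C1C=C[C@@H](OC(=O)C(C)Br)[C@H](C#C[Si](C)(C)C)[C@H]1CC=C | intermediate
11 | (3S,3aS,6R,7S,7aR)-6-allyl-3-methyl-7-[(trimethylsilyl)ethynyl]octahydro-1-benzofuran-2,5-dione | O=C1C[C@H]2[C@H](C)C(=O)O[C@H]2[C@H](C#C[Si](C)(C)C)[C@H]1CC=C | intermediate
12 | (3S,3aS,6R,7S,7aR)-6-allyl-7-ethynyl-3-methyloctahydro-1-benzofuran-2,5-dione | O=C1C[C@H]2[C@H](C)C(=O)O[C@H]2[C@H](C#C)[C@H]1CC=C | intermediate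
13 | 2-[(3S,3aS,6R,7S,7aR)-7-ethynyl-3-methyl-2,5-dioxooctahydro-1-benzofuran-6-yl]acetaldehyde | O=C1C[C@H]2[C@H](C)C(=O)O[C@H]2[C@H](C#C)[C@H]1CC=O | intermediate
14 | (2S,3R,4S,8R,10S,11S)-10-hydroxy-1-methylidene-6-oxo-trans-hydrindane with cis-fused γ-lactone O(C3)–C12(=O)–C11H(CH3)–C4 | O=C1C[C@H]2[C@H](C)C(=O)O[C@H]2[C@@H]3C(=C)[C@@H](O)C[C@@H]13 | intermediate
15 | vinylmagnesium bromide | C=C[Mg]Br | starting material
16 | (2S,3R,4S,6R,8R,10S,11S)-6-ethenyl-6,10-dihydroxy-1-methylidene-trans-hydrindane 3,12-lactone | C=C[C@]1(O)C[C@H]2[C@H](C)C(=O)O[C@H]2[C@@H]3C(=C)[C@@H](O)C[C@@H]13 | intermediate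
17 | (2S)-2-[(2S,3R,4S,6R,8R,10S)-6-ethenyl-3,6,10-trihydroxy-1-methylidene-trans-hydrindan-4-yl]-N-methoxy-N-methylpropanamide | C=C[C@]1(O)C[C@@H]([C@H](C)C(=O)N(C)OC)[C@@H](O)[C@@H]2C(=C)[C@@H](O)C[C@@H]12 | intermediate
18 | 3,10-bis(triethylsilyl) ether of 17 | C=C[C@]1(O)C[C@@H]([C@H](C)C(=O)N(C)OC)[C@@H](O[Si](CC)(CC)CC)[C@@H]2C(=C)[C@@H](O[Si](CC)(CC)CC)C[C@@H]12 | intermediate
19 | (2S)-2-[(2S,3R,4S,6R,8R,10S)-6-ethenyl-6-hydroxy-1-methylidene-3,10-bis(triethylsilyloxy)-trans-hydrindan-4-yl]propanal | C=C[C@]1(O)C[C@@H]([C@H](C)C=O)[C@@H](O[Si](CC)(CC)CC)[C@@H]2C(=C)[C@@H](O[Si](CC)(CC)CC)C[C@@H]12 | intermediate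
20 | 1-chloro-3-methylbut-2-ene | CC(C)=CCCl | starting material
21 | (3-methylbut-2-enyl)barium chloride | CC(C)=CC[Ba]Cl | intermediate
22 | (2S,3S)-2-[(2S,3R,4S,6R,8R,10S)-6-ethenyl-6-hydroxy-1-methylidene-3,10-bis(triethylsilyloxy)-trans-hydrindan-4-yl]-6-methylhept-5-en-3-ol | C=C[C@]1(O)C[C@@H]([C@H](C)[C@H](CC=C(C)C)O)[C@@H](O[Si](CC)(CC)CC)[C@@H]2C(=C)[C@@H](O[Si](CC)(CC)CC)C[C@@H]12 | intermediate
23 | 12-acetate of 22 | C=C[C@]1(O)C[C@@H]([C@H](C)[C@H](CC=C(C)C)OC(C)=O)[C@@H](O[Si](CC)(CC)CC)[C@@H]2C(=C)[C@@H](O[Si](CC)(CC)CC)C[C@@H]12 | intermediate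
24 | (2S,3R,4S,8R,10S)-4-[(2S,3S)-3-acetoxy-6-methylhept-5-en-2-yl]-1,7-dimethylidene-3,10-bis(triethylsilyloxy)-trans-bicyclo[5.3.0]decan-6-one | C=C1[C@H]2[C@H](O[Si](CC)(CC)CC)[C@H]([C@H](C)[C@H](CC=C(C)C)OC(C)=O)CC(=O)C(=C)[C@@H]2C[C@@H]1O[Si](CC)(CC)CC | intermediate
25 | (6R)-alcohol from 24 (3,10-bis(triethylsilyl) ether of the target) | C=C1[C@H]2[C@H](O[Si](CC)(CC)CC)[C@H]([C@H](C)[C@H](CC=C(C)C)OC(C)=O)C[C@@H](O)C(=C)[C@@H]2C[C@@H]1O[Si](CC)(CC)CC | intermediate
26 | (2S,3R,4S,6R,8R,10S)-4-[(2S,3S)-3-acetoxy-6-methylhept-5-en-2-yl]-1,7-dimethylidene-trans-bicyclo[5.3.0]decane-3,6,10-triol | C=C1[C@H]2[C@H](O)[C@H]([C@H](C)[C@H](CC=C(C)C)OC(C)=O)C[C@@H](O)C(=C)[C@@H]2C[C@@H]1O | target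

**Totals**
Total step count: 14. Longest linear sequence: 14 steps (from 1).

**Three steps most likely to fail**

Step 13 (the proposed ring expansion; risk: no 1,2-shift without strain release, or migration of C5 instead of C8). The fallback uses known chemistry, sets out from 23 and comes back at 24. VO(acac)2/t-BuOOH epoxidises the vinyl group under direction of the tertiary hydroxyl to give epoxy alcohol F1. ZnBr2 in CH2Cl2 then opens the epoxide at C7 with 1,2-shift of C8 (semipinacol rearrangement of a 2,3-epoxy alcohol) to give hydroxymethyl ketone F2. MsCl/Et3N converts it into mesylate F3, which DBU eliminates to enone 24.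

Step 6 (risk: competing reduction of the C6 ketone and uncertain C10 selectivity; a nickel-templated closure is expected to favour the wrong C10 epimer). The fallback sets out from 13 and comes back at 16, and moves control of C10 from the cyclisation to a reagent-controlled ketone reduction. Whatever C10 mixture the cyclisation gives, hydroxy ketone F4, is taken through the conditions of step 7 to diol F5. MnO2 oxidises only the secondary allylic alcohol to enone F6. (R)-2-methyl-CBS-oxazaborolidine/catecholborane then reduces F6 to the 10S alcohol 16.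

Step 11 (risk: γ-attack giving the reverse-prenyl isomer, and only moderate Felkin–Anh selectivity at C12). The fallback sets out from 19 and comes back at 22. Allylboration with (−)-Ipc2B(allyl), the antipode matched with Felkin–Anh control, gives homoallylic alcohol F7 under reagent control. Cross-metathesis with 2-methyl-2-butene (second-generation Grubbs catalyst), stopped once the unhindered terminal alkene is consumed, turns the allyl group into the prenyl group of 22.

**Further compounds**
F1 | step 13 | 6-(oxiran-2-yl) analogue of 23 (tertiary α-hydroxy epoxide, both epoxide epimers) | O[C@@]1(C2CO2)C[C@@H]([C@H](C)[C@H](CC=C(C)C)OC(C)=O)[C@@H](O[Si](CC)(CC)CC)[C@@H]3C(=C)[C@@H](O[Si](CC)(CC)CC)C[C@@H]13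
F2 | step 13 | 7-(hydroxymethyl) analogue of 24 with saturated C7 (both C7 epimers) | C=C1[C@H]2[C@H](O[Si](CC)(CC)CC)[C@H]([C@H](C)[C@H](CC=C(C)C)OC(C)=O)CC(=O)C(CO)[C@@H]2C[C@@H]1O[Si](CC)(CC)CC
F3 | step 13 | methanesulfonate of F2 | C=C1[C@H]2[C@H](O[Si](CC)(CC)CC)[C@H]([C@H](C)[C@H](CC=C(C)C)OC(C)=O)CC(=O)C(COS(C)(=O)=O)[C@@H]2C[C@@H]1O[Si](CC)(CC)CC
F4 | step 6 | C10-epimer mixture of hydroxy keto lactone 14 | O=C1C[C@H]2[C@H](C)C(=O)O[C@H]2[C@@H]3C(=C)C(O)C[C@@H]13
F5 | step 6 | C10-epimer mixture of diol 16 | C=C[C@]1(O)C[C@H]2[C@H](C)C(=O)O[C@H]2[C@@H]3C(=C)C(O)C[C@@H]13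
F6 | step 6 | 10-oxo analogue of 16 (α-methylene cyclopentanone) | C=C[C@]1(O)C[C@H]2[C@H](C)C(=O)O[C@H]2[C@@H]3C(=C)C(=O)C[C@@H]13
F7 | step 11 | (2S,3S)-2-[(2S,3R,4S,6R,8R,10S)-6-ethenyl-6-hydroxy-1-methylidene-3,10-bis(triethylsilyloxy)-trans-hydrindan-4-yl]hex-5-en-3-ol | C=C[C@]1(O)C[C@@H]([C@H](C)[C@H](CC=C)O)[C@@H](O[Si](CC)(CC)CC)[C@@H]2C(=C)[C@@H](O[Si](CC)(CC)CC)C[C@@H]12
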